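**Retrosynthetic overview**

1. C14–C15 is cut between two alkenyl carbons. A C18 ring-A dienediyne with a free terminal alkyne C13≡C14 (15), one CH3 from Me3Al (C20) and a C21 ring-B tetraenyl iodide (37) are joined in one flask by Zr-catalysed syn-methylalumination followed by Pd/Zn alkenyl–alkenyl coupling. The enabling feature is the methyl-branched E double bond C13(CH3)=C14H that sits directly on the C14–C15 bond, which is the retron of a terminal-alkyne carbometalation; the only other alkyne, C7≡C8, is internal and shielded by the C1 gem-dimethyl and C5 methyl groups of ring A and by C9–CH3.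
2. Ring-B half: the enolised 6',8'-diketone comes from aldol addition and oxidation (C7'–C8') of cyclopentyl methyl ketone 26 with iodotetraenal 34. Aldehyde 34 comes from a Stille coupling (C10'–C11') and a Takai olefination (C15'=C15).
3. Ring B (cyclopentane C1'–C5') is made by Lewis-acid ring contraction of a hydroxyl-directed 5,6-epoxide of a tetramethylcyclohexenol, copying the presumed biogenesis of such cyclopentyl ketone end groups from 5,6-epoxides. The directing hydroxyl is then inverted at C3' by a Mitsunobu reaction.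
4. Ring A (cyclohexene C1–C6) is kept from ketoisophorone: C6–C7 by acetylide addition, oxygen moved to C4 by oxidative 1,3-transposition, and the trans-3,4-diol by hydroxyl-directed reduction.
5. Both rings derive from ketoisophorone by enantiodivergent transfer hydrogenation. Ring A keeps its size throughout (steps 4–10), ring B is formed by contraction in step 16, and no ring is formed in or after the key step.

Key step: step 28

Assumption: the target is drawn as the C8' enol of a 6',8'-diketone; the diketone formed in step 27 is taken to rest in this hydrogen-bonded enol form (carotenoid numbering C1–C20 and C1'–C20' is used for positions).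

**Route**

Step 1
Reactants: 1 3-bromo-1-(trimethylsilyl)prop-1-yne
Product: 2 diethyl [3-(trimethylsilyl)prop-2-yn-1-yl]phosphonate
Conditions: P(OEt)3 (1.2 equiv), neat, 110 °C, EtBr distilled off
Reagents that add atoms: triethyl phosphite, CCOP(OCC)OCC
Why: Michaelis–Arbuzov reaction of a primary propargylic bromide, the silyl cap on the alkyne disfavouring the SN2' (allenyl) pathway.

Step 2
Reactants: 3 (E)-3-methylpent-2-en-4-yn-1-ol
Product: 4 (E)-3-methylpent-2-en-4-ynal
Conditions: MnO2 (excess), CH2Cl2, 23 °C; filtered solution used directly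
Reagents that add atoms: none
Why: MnO2 allylic oxidation should give the volatile enal without touching the terminal alkyne or the E double bond (the later C9=C10).

Step 3
Reactants: 2 diethyl [3-(trimethylsilyl)prop-2-yn-1-yl]phosphonate; 4 (E)-3-methylpent-2-en-4-ynal
Product: 6 trimethyl[(3E,5E)-6-methylocta-3,5-dien-1,7-diyn-1-yl]silane, via lithiated phosphonate 5 (not isolated)
Conditions: 2, LiN(SiMe3)2 (1.0 equiv), THF, −78 °C; then 4, −78 → 0 °C
Reagents that add atoms: none
Why: Horner–Wadsworth–Emmons olefination with a propargyl-stabilised phosphonate anion should form the C11=C12 double bond mainly as the E isomer, any Z isomer being removable by chromatography.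

Step 4
Reactants: 7 2,6,6-trimethylcyclohex-2-ene-1,4-dione (ketoisophorone)
Product: 8 (S)-4-hydroxy-2,6,6-trimethylcyclohex-2-en-1-one
Conditions: RuCl[(S,S)-TsDPEN](p-cymene) (0.5 mol%), KOH (cat.), i-PrOH, 23 °C
Reagents that add atoms: none
Why: Noyori-type asymmetric transfer hydrogenation should reduce only the unhindered C4 carbonyl (the C1 carbonyl is flanked by the gem-dimethyl carbon and C2–CH3), and the (S,S) ligand is expected, by the CH/π model that treats the alkenyl side like an aryl group, to give the (S)-carbinol that becomes C3 of ring A.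

Step 5
Reactants: 8 (S)-4-hydroxy-2,6,6-trimethylcyclohex-2-en-1-one
Product: 9 (S)-4-[(tert-butyldimethylsilyl)oxy]-2,6,6-trimethylcyclohex-2-en-1-one
Conditions: t-BuMe2SiCl, imidazole, DMF, 23 °C
Reagents that add atoms: tert-butyldimethylsilyl chloride, CC(C)(C)[Si](C)(C)Cl
Why: standard silylation of a secondary alcohol, needed so that the acetylide and the chromium oxidant of the next two steps leave C3 alone.

Step 6
Reactants: 6 trimethyl[(3E,5E)-6-methylocta-3,5-dien-1,7-diyn-1-yl]silane; 9 (S)-silyloxy enone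
Product: 11 (4S)-4-[(tert-butyldimethylsilyl)oxy]-2,6,6-trimethyl-1-[(3E,5E)-3-methyl-8-(trimethylsilyl)octa-3,5-dien-1,7-diyn-1-yl]cyclohex-2-en-1-ol (both C1 epimers), via lithium acetylide 10 (not isolated)
Conditions: 6, n-BuLi (1.0 equiv), THF, −78 °C; then 9, −78 → −20 °C; H2O
Reagents that add atoms: none
Why: 1,2-addition of a lithium acetylide to the hindered enone carbonyl, which has no α-hydrogen on the gem-dimethyl side, forms C6–C7, and the new carbinol centre is formed as a mixture that is erased in step 7.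

Step 7
Reactants: 11 tertiary alkynyl allylic alcohol
Product: 12 (S)-6-[(tert-butyldimethylsilyl)oxy]-2,4,4-trimethyl-3-[(3E,5E)-3-methyl-8-(trimethylsilyl)octa-3,5-dien-1,7-diyn-1-yl]cyclohex-2-en-1-one
Conditions: [C5H5NH][CrO3Cl] (pyridinium chlorochromate, 2.5 equiv), Celite, CH2Cl2, 23 °C
Reagents that add atoms: pyridinium chlorochromate, [O-][Cr](=O)(=O)Cl.c1cc[nH+]cc1
Why: Babler–Dauben oxidative transposition, in which the tertiary allylic chromate ester shifts [3,3] to C4 and is oxidised there, should give the enone with the tetrasubstituted C5=C6 double bond conjugated to the alkyne and leave the C3 silyloxy centre untouched.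

Step 8
Reactants: 12 silyloxy enone
Product: 13 (S)-6-hydroxy-2,4,4-trimethyl-3-[(3E,5E)-3-methylocta-3,5-dien-1,7-diyn-1-yl]cyclohex-2-en-1-one
Conditions: Bu4NF (2.5 equiv), AcOH (2.5 equiv), THF, 0 → 23 °C, argon
Reagents that add atoms: none
Why: fluoride should cleave the O–Si bond of the secondary silyl ether and the C(sp)–Si bond in one operation (desilylation), the acetic acid buffer keeping the base- and air-sensitive α-ketol from enolising.

Step 9
Reactants: 13 α-hydroxy enone
Product: 14 (1S,2S)-3,5,5-trimethyl-4-[(3E,5E)-3-methylocta-3,5-dien-1,7-diyn-1-yl]cyclohex-3-ene-1,2-diol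
Conditions: Me4NBH(OAc)3 (4 equiv), MeCN/AcOH (1:1), −20 °C
Reagents that add atoms: none
Why: Evans–Saksena-type hydroxyl-directed reduction, in which the C3 oxygen binds the triacetoxyborohydride and delivers hydride to the C4 carbonyl on its own face, should place the new C4 hydroxyl trans to the C3 hydroxyl ((4S)).

Step 10
Reactants: 14 trans-diol
Product: 15 {[(1S,2S)-3,5,5-trimethyl-4-[(3E,5E)-3-methylocta-3,5-dien-1,7-diyn-1-yl]cyclohex-3-ene-1,2-diyl]bis(oxy)}bis(triethylsilane)
Conditions: Et3SiOTf (2.5 equiv), 2,6-lutidine, CH2Cl2, −78 → 0 °C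
Reagents that add atoms: triethylsilyl trifluoromethanesulfonate, CC[Si](CC)(CC)OS(=O)(=O)C(F)(F)F
Why: silyl triflate silylation protects both secondary hydroxyls, including the hindered allylic one at C4, while the terminal alkyne is inert to these conditions.

Step 11
Reactants: 7 2,6,6-trimethylcyclohex-2-ene-1,4-dione (ketoisophorone)
Product: 16 (R)-4-hydroxy-2,6,6-trimethylcyclohex-2-en-1-one
Conditions: RuCl[(R,R)-TsDPEN](p-cymene) (0.5 mol%), KOH (cat.), i-PrOH, 23 °C
Reagents that add atoms: none
Why: the same Noyori-type transfer hydrogenation with the enantiomeric ligand should give the (R)-carbinol, whose hydroxyl will direct the epoxidation of step 15 and be inverted in step 17.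

Step 12
Reactants: 16 (R)-4-hydroxy-2,6,6-trimethylcyclohex-2-en-1-one
Product: 17 (R)-4-[(tert-butyldimethylsilyl)oxy]-2,6,6-trimethylcyclohex-2-en-1-one
Conditions: t-BuMe2SiCl, imidazole, DMF, 23 °C
Reagents that add atoms: tert-butyldimethylsilyl chloride, CC(C)(C)[Si](C)(C)Cl
Why: standard silylation, so that the hydride and Grignard reagents of the next two steps meet no acidic hydroxyl.

Step 13
Reactants: 17 (R)-silyloxy enone
Product: 19 (S)-4-[(tert-butyldimethylsilyl)oxy]-2,6,6-trimethylcyclohex-1-en-1-yl trifluoromethanesulfonate, via lithium enolate 18 (not isolated)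
Conditions: LiBH(s-Bu)3 (1.1 equiv), THF, −78 °C; then PhNTf2, −78 → 0 °C
Reagents that add atoms: N-phenylbis(trifluoromethanesulfonimide), O=S(=O)(N(c1ccccc1)S(=O)(=O)C(F)(F)F)C(F)(F)F
Why: the bulky borohydride should add hydride 1,4 to this enone, whose carbonyl is shielded and whose β-carbon carries no alkyl group, and the regiodefined enolate is trapped on oxygen (conjugate reduction and enolate triflation) without touching the carbinol centre.

Step 14
Reactants: 19 enol triflate
Product: 21 (S)-3,4,5,5-tetramethylcyclohex-3-en-1-ol, via silyl ether 20 (not isolated)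
Conditions: MeMgBr (1.5 equiv), Fe(acac)3 (5 mol%), THF/NMP, −30 → 0 °C; then Bu4NF, THF, 23 °C
Reagents that add atoms: methylmagnesium bromide, C[Mg]Br
Why: Kochi-type iron-catalysed cross-coupling of the enol triflate with MeMgBr should install the fourth methyl group without moving the tetrasubstituted double bond, and fluoride then frees the homoallylic hydroxyl that directs step 15.

Step 15
Reactants: 21 (S)-3,4,5,5-tetramethylcyclohex-3-en-1-ol
Product: 22 (1R,3R,6S)-1,5,5,6-tetramethyl-7-oxabicyclo[4.1.0]heptan-3-ol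
Conditions: VO(acac)2 (5 mol%), t-BuOOH (1.5 equiv), CH2Cl2, 0 → 23 °C
Reagents that add atoms: tert-butyl hydroperoxide, CC(C)(C)OO
Why: vanadium-catalysed hydroxyl-directed epoxidation, in which the homoallylic alkoxide holds the metal peroxide, should deliver oxygen to the electron-rich tetrasubstituted alkene on the face of the hydroxyl and so set both epoxide carbons (1R,6S).

Step 16
Reactants: 22 syn-epoxy alcohol
Product: 23 1-[(1R,4R)-4-hydroxy-1,2,2-trimethylcyclopentyl]ethan-1-one
Conditions: BF3·OEt2 (1.5 equiv), CH2Cl2, −78 °C, then aq. NaHCO3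
Reagents that add atoms: none
Why: Meinwald (semipinacol) rearrangement, in which Lewis-acid opening of the fully substituted epoxide is followed by migration of a ring bond anti to the departing oxygen, should contract ring B from six to five members; both possible modes (C1 to C5 or C4 to C6 shift) converge on the same ketone, the quaternary centre (R) follows from the epoxide configuration by inversion, and the syn hydroxyl cannot reach the cationic carbon from the rear.

Step 17
Reactants: 23 cis-hydroxy ketone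
Product: 24 (1S,3R)-3-acetyl-3,4,4-trimethylcyclopentyl 4-nitrobenzoate
Conditions: 4-O2NC6H4CO2H, PPh3, i-PrO2CN=NCO2i-Pr, THF, 0 → 23 °C
Reagents that add atoms: 4-nitrobenzoic acid, OC(=O)c1ccc(cc1)[N+](=O)[O-]
Why: Mitsunobu esterification displaces the activated secondary cyclopentanol oxygen by SN2 and so inverts C3' to the (S) configuration, trans to the acetyl group.

Step 18
Reactants: 24 4-nitrobenzoate
Product: 25 1-[(1R,4S)-4-hydroxy-1,2,2-trimethylcyclopentyl]ethan-1-one
Conditions: K2CO3, MeOH, 23 °C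
Reagents that add atoms: none
Why: mild methanolysis of the electron-poor aryl ester (transesterification) frees the alcohol, and the quaternary α-carbon of the ketone cannot epimerise.

Step 19
Reactants: 25 trans-hydroxy ketone
Product: 26 1-[(1R,4S)-1,2,2-trimethyl-4-[(triethylsilyl)oxy]cyclopentyl]ethan-1-one
Conditions: Et3SiCl, imidazole, DMF, 23 °C
Reagents that add atoms: triethylsilyl chloride, CC[Si](Cl)(CC)CC
Why: standard silylation, giving an ether that tolerates the enolate, oxidation and organometallic steps and leaves together with the ring-A ethers at the end.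

Step 20
Reactants: 3 (E)-3-methylpent-2-en-4-yn-1-ol
Product: 27 (2E,4E)-3-methyl-5-(tributylstannyl)penta-2,4-dien-1-ol
Conditions: Bu3SnH, PdCl2(PPh3)2 (2 mol%), THF, 0 °C
Reagents that add atoms: tributyltin hydride, CCCC[SnH](CCCC)CCCC
Why: palladium-catalysed syn-hydrostannation of the terminal alkyne should put tin on the terminal carbon (C11') and give the E-alkenylstannane (C11'=C12').

Step 21
Reactants: 27 stannyl dienol
Product: 28 (2E,4E)-3-methyl-5-(tributylstannyl)penta-2,4-dienal
Conditions: MnO2 (excess), CH2Cl2, 23 °C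
Reagents that add atoms: none
Why: MnO2 allylic oxidation is neutral and should leave the alkenylstannane intact.

Step 22
Reactants: 29 prop-2-yn-1-ol
Product: 31 (E)-3-iodo-2-methylprop-2-en-1-ol, via alkenylalane 30 (not isolated)
Conditions: Me3Al (3 equiv), Cp2ZrCl2 (0.25 equiv), CH2Cl2, 0 → 23 °C; then I2, THF, −30 → 0 °C
Reagents that add atoms: trimethylaluminium, C[Al](C)C; iodine, II
Why: zirconium-catalysed syn-methylalumination (Negishi carboalumination) of the aluminium alkoxide of propargyl alcohol puts CH3 on C9' and aluminium on C10', and iodinolysis with retention gives the E-iodide.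

Step 23
Reactants: 28 stannyl dienal; 31 (E)-3-iodo-2-methylprop-2-en-1-ol
Product: 32 (2E,4E,6E)-8-hydroxy-3,7-dimethylocta-2,4,6-trienal
Conditions: Pd2(dba)3 (2.5 mol%), AsPh3 (20 mol%), NMP, 23 °C, dark
Reagents that add atoms: none
Why: Stille coupling joins C10' to C11' with retention of both double-bond geometries and tolerates the free hydroxyl and the aldehyde.

Step 24
Reactants: 32 hydroxy trienal
Product: 33 (2E,4E,6E,8E)-9-iodo-2,6-dimethylnona-2,4,6,8-tetraen-1-ol
Conditions: CrCl2 (8 equiv), CHI3 (3 equiv), THF/1,4-dioxane, 0 → 23 °C, dark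
Reagents that add atoms: iodoform, IC(I)I
Why: Takai olefination, in which the geminal dichromium species from CHI3 adds to the aldehyde and eliminates, should give the E-iodoalkene (C15'=C15), the weakly basic reagent tolerating the free primary hydroxyl when CrCl2 is in excess.

Step 25
Reactants: 33 iodotetraenol
Product: 34 (2E,4E,6E,8E)-9-iodo-2,6-dimethylnona-2,4,6,8-tetraenal
Conditions: MnO2 (excess), CH2Cl2, 23 °C, dark
Reagents that add atoms: none
Why: MnO2 allylic oxidation gives the C8' aldehyde without affecting the alkenyl iodide.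

Step 26
Reactants: 26 silyl-protected cyclopentyl methyl ketone; 34 iodotetraenal
Product: 36 (4E,6E,8E,10E)-3-hydroxy-11-iodo-4,8-dimethyl-1-[(1R,4S)-1,2,2-trimethyl-4-[(triethylsilyl)oxy]cyclopentyl]undeca-4,6,8,10-tetraen-1-one (both C3 epimers), via lithium enolate 35 (not isolated)
Conditions: 26, LiN(i-Pr)2 (1.05 equiv), THF, −78 °C; then 34, −78 °C; H2O
Reagents that add atoms: none
Why: the ketone can enolise only at its CH3 group because the other α-carbon is quaternary, so a single lithium enolate adds 1,2 to the enal (aldol addition) to form C7'–C8', and the new carbinol centre is removed in step 27.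

Step 27
Reactants: 36 aldol
Product: 37 (2Z,4E,6E,8E,10E)-3-hydroxy-11-iodo-4,8-dimethyl-1-[(1R,4S)-1,2,2-trimethyl-4-[(triethylsilyl)oxy]cyclopentyl]undeca-2,4,6,8,10-pentaen-1-one
Conditions: Dess–Martin periodinane, NaHCO3, CH2Cl2, 0 → 23 °C, dark
Reagents that add atoms: none
Why: Dess–Martin oxidation of the β-hydroxy ketone gives the 1,3-diketone, which should settle as the conjugated, hydrogen-bonded C8' enol.

Step 28
Reactants: 15 ring-A dienediyne bis(triethylsilyl) ether; 37 ring-B tetraenyl iodide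
Product: 40 (3S,4S,3'S,5'R)-8'-hydroxy-3,4,3'-tris[(triethylsilyl)oxy]-7,8-didehydro-β,κ-caroten-6'-one, via alkenylalane 38 (not isolated), via aluminium chelate 39 (not isolated)
Conditions: 15, Me3Al (2.5 equiv), Cp2ZrCl2 (0.5 equiv), ClCH2CH2Cl, 23 °C, then volatiles removed; 37, Me3Al (1.0 equiv), THF, 0 °C; both combined with ZnCl2 (1 equiv), Pd2(dba)3 (2.5 mol%), P(2-furyl)3 (10 mol%), THF/DMF, 23 °C, dark; aq. potassium sodium tartrate
Reagents that add atoms: trimethylaluminium, C[Al](C)C
Why: Cp2ZrCl2-catalysed syn-methylalumination adds CH3–Al across the terminal C13≡C14 triple bond of 15 (CH3 to C13, aluminium to C14), and the (E)-alkenyldimethylalane 38 is then passed through zinc to zerovalent palladium, which has inserted into the C15–I bond of 39, and reductive elimination forms C14–C15. The closest known reaction type is the one-flask zirconium-catalysed carboalumination and palladium/zinc alkenyl–alkenyl (Negishi) cross-coupling used for methyl-branched all-E polyenes, carotenoid chains included. No ring is closed and no sp3 stereocentre is made; the new stereo-element is the trisubstituted C13=C14 double bond, whose E geometry is fixed by the suprafacial addition of CH3–Al and carried through transmetalation and reductive elimination with retention, as is the E geometry of C15=C15' of the iodide. The step needs chemoselectivity for the terminal over the internal alkyne, which should follow from the much slower carbometalation of disubstituted alkynes and from the shielding of C7≡C8 by the C1 gem-dimethyl, C5 methyl and C9 methyl groups, and it needs aluminium at the terminal carbon, the normal regiochemistry for conjugated terminal enynes. Protonolysis of the alkenyl metal by the acidic enol of the 6',8'-diketone is avoided by turning 37 into its dimethylaluminium chelate 39 with one equivalent of Me3Al before the partners are mixed, and the tartrate work-up returns the free enol.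

Step 29
Reactants: 40 tris(triethylsilyl) ether
Product: 41 (3S,4S,3'S,5'R)-3,4,3',8'-tetrahydroxy-7,8-didehydro-β,κ-caroten-6'-one (target)
Conditions: HF·pyridine, pyridine, THF, 0 → 23 °C, dark, argon
Reagents that add atoms: none
Why: pyridine-buffered HF should cleave the three triethylsilyl ethers (desilylation) under conditions mild enough not to ionise the allylic C4 hydroxyl, isomerise the polyene or cleave the enolised diketone.

**Compound list**

1 | 3-bromo-1-(trimethylsilyl)prop-1-yne | C[Si](C)(C)C#CCBr | starting material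
2 | diethyl [3-(trimethylsilyl)prop-2-yn-1-yl]phosphonate | CCOP(=O)(CC#C[Si](C)(C)C)OCC | intermediate
3 | (E)-3-methylpent-2-en-4-yn-1-ol | C#C/C(C)=C/CO | starting material
4 | (E)-3-methylpent-2-en-4-ynal | C#C/C(C)=C/C=O | intermediate
5 | lithium salt of the α-carbanion of phosphonate 2 | [Li+].CCOP(=O)([CH-]C#C[Si](C)(C)C)OCC | intermediate (not isolated)
6 | trimethyl[(3E,5E)-6-methylocta-3,5-dien-1,7-diyn-1-yl]silane | C#C/C(C)=C/C=C/C#C[Si](C)(C)C | intermediate
7 | 2,6,6-trimethylcyclohex-2-ene-1,4-dione (ketoisophorone) | CC1=CC(=O)CC(C)(C)C1=O | starting material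
8 | (S)-4-hydroxy-2,6,6-trimethylcyclohex-2-en-1-one | CC1(C)C[C@H](O)C=C(C)C1=O | intermediate
9 | (S)-4-[(tert-butyldimethylsilyl)oxy]-2,6,6-trimethylcyclohex-2-en-1-one | CC1(C)C[C@H](O[Si](C)(C)C(C)(C)C)C=C(C)C1=O | intermediate
10 | lithium acetylide of 6 | [Li+].[C-]#C/C(C)=C/C=C/C#C[Si](C)(C)C | intermediate (not isolated)
11 | (4S)-4-[(tert-butyldimethylsilyl)oxy]-2,6,6-trimethyl-1-[(3E,5E)-3-methyl-8-(trimethylsilyl)octa-3,5-dien-1,7-diyn-1-yl]cyclohex-2-en-1-ol, both C1 epimers | CC1(C)C[C@H](O[Si](C)(C)C(C)(C)C)C=C(C)C1(O)C#C/C(C)=C/C=C/C#C[Si](C)(C)C | intermediate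
12 | (S)-6-[(tert-butyldimethylsilyl)oxy]-2,4,4-trimethyl-3-[(3E,5E)-3-methyl-8-(trimethylsilyl)octa-3,5-dien-1,7-diyn-1-yl]cyclohex-2-en-1-one | CC1=C(C#C/C(C)=C/C=C/C#C[Si](C)(C)C)C(C)(C)C[C@H](O[Si](C)(C)C(C)(C)C)C1=O | intermediate
13 | (S)-6-hydroxy-2,4,4-trimethyl-3-[(3E,5E)-3-methylocta-3,5-dien-1,7-diyn-1-yl]cyclohex-2-en-1-one | CC1=C(C#C/C(C)=C/C=C/C#C)C(C)(C)C[C@H](O)C1=O | intermediate
14 | (1S,2S)-3,5,5-trimethyl-4-[(3E,5E)-3-methylocta-3,5-dien-1,7-diyn-1-yl]cyclohex-3-ene-1,2-diol | CC1=C(C#C/C(C)=C/C=C/C#C)C(C)(C)C[C@H](O)[C@H]1O | intermediate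
15 | {[(1S,2S)-3,5,5-trimethyl-4-[(3E,5E)-3-methylocta-3,5-dien-1,7-diyn-1-yl]cyclohex-3-ene-1,2-diyl]bis(oxy)}bis(triethylsilane) | CC1=C(C#C/C(C)=C/C=C/C#C)C(C)(C)C[C@H](O[Si](CC)(CC)CC)[C@H]1O[Si](CC)(CC)CC | intermediate
16 | (R)-4-hydroxy-2,6,6-trimethylcyclohex-2-en-1-one | CC1(C)C[C@@H](O)C=C(C)C1=O | intermediate
17 | (R)-4-[(tert-butyldimethylsilyl)oxy]-2,6,6-trimethylcyclohex-2-en-1-one | CC1(C)C[C@@H](O[Si](C)(C)C(C)(C)C)C=C(C)C1=O | intermediate
18 | lithium (S)-4-[(tert-butyldimethylsilyl)oxy]-2,6,6-trimethylcyclohex-1-en-1-olate | [Li+].CC1(C)C[C@@H](O[Si](C)(C)C(C)(C)C)CC(C)=C1[O-] | intermediate (not isolated)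
19 | (S)-4-[(tert-butyldimethylsilyl)oxy]-2,6,6-trimethylcyclohex-1-en-1-yl trifluoromethanesulfonate | CC1(C)C[C@@H](O[Si](C)(C)C(C)(C)C)CC(C)=C1OS(=O)(=O)C(F)(F)F | intermediate
20 | tert-butyldimethyl{[(1S)-3,4,5,5-tetramethylcyclohex-3-en-1-yl]oxy}silane | CC1(C)C[C@@H](O[Si](C)(C)C(C)(C)C)CC(C)=C1C | intermediate (not isolated)
21 | (S)-3,4,5,5-tetramethylcyclohex-3-en-1-ol | CC1(C)C[C@@H](O)CC(C)=C1C | intermediate
22 | (1R,3R,6S)-1,5,5,6-tetramethyl-7-oxabicyclo[4.1.0]heptan-3-ol (epoxide syn to hydroxyl) | CC1(C)C[C@@H](O)C[C@@]2(C)O[C@@]12C | intermediate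
23 | 1-[(1R,4R)-4-hydroxy-1,2,2-trimethylcyclopentyl]ethan-1-one (hydroxyl cis to acetyl) | CC(=O)[C@]1(C)C[C@H](O)CC1(C)C | intermediate
24 | (1S,3R)-3-acetyl-3,4,4-trimethylcyclopentyl 4-nitrobenzoate | CC(=O)[C@]1(C)C[C@@H](OC(=O)c2ccc(cc2)[N+](=O)[O-])CC1(C)C | intermediate
25 | 1-[(1R,4S)-4-hydroxy-1,2,2-trimethylcyclopentyl]ethan-1-one (hydroxyl trans to acetyl) | CC(=O)[C@]1(C)C[C@@H](O)CC1(C)C | intermediate
26 | 1-[(1R,4S)-1,2,2-trimethyl-4-[(triethylsilyl)oxy]cyclopentyl]ethan-1-one | CC(=O)[C@]1(C)C[C@@H](O[Si](CC)(CC)CC)CC1(C)C | intermediate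
27 | (2E,4E)-3-methyl-5-(tributylstannyl)penta-2,4-dien-1-ol | CCCC[Sn](CCCC)(CCCC)/C=C/C(C)=C/CO | intermediate
28 | (2E,4E)-3-methyl-5-(tributylstannyl)penta-2,4-dienal | CCCC[Sn](CCCC)(CCCC)/C=C/C(C)=C/C=O | intermediate
29 | prop-2-yn-1-ol | C#CCO | starting material
30 | (E)-{3-[(dimethylalumanyl)oxy]-2-methylprop-1-en-1-yl}dimethylalumane | C[Al](C)/C=C(C)/CO[Al](C)C | intermediate (not isolated)
31 | (E)-3-iodo-2-methylprop-2-en-1-ol | OC/C(C)=C/I | intermediate
32 | (2E,4E,6E)-8-hydroxy-3,7-dimethylocta-2,4,6-trienal | O=C/C=C(C)/C=C/C=C(C)/CO | intermediate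
33 | (2E,4E,6E,8E)-9-iodo-2,6-dimethylnona-2,4,6,8-tetraen-1-ol | OC/C(C)=C/C=C/C(C)=C/C=C/I | intermediate
34 | (2E,4E,6E,8E)-9-iodo-2,6-dimethylnona-2,4,6,8-tetraenal | O=C/C(C)=C/C=C/C(C)=C/C=C/I | intermediate
35 | lithium enolate of 26 (enolate of the acetyl CH3 group) | [Li+].[O-]C(=C)[C@]1(C)C[C@@H](O[Si](CC)(CC)CC)CC1(C)C | intermediate (not isolated)
36 | (4E,6E,8E,10E)-3-hydroxy-11-iodo-4,8-dimethyl-1-[(1R,4S)-1,2,2-trimethyl-4-[(triethylsilyl)oxy]cyclopentyl]undeca-4,6,8,10-tetraen-1-one, both C3 epimers | I/C=C/C=C(C)/C=C/C=C(C)/C(O)CC(=O)[C@]1(C)C[C@@H](O[Si](CC)(CC)CC)CC1(C)C | intermediate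
37 | (2Z,4E,6E,8E,10E)-3-hydroxy-11-iodo-4,8-dimethyl-1-[(1R,4S)-1,2,2-trimethyl-4-[(triethylsilyl)oxy]cyclopentyl]undeca-2,4,6,8,10-pentaen-1-one | I/C=C/C=C(C)/C=C/C=C(C)/C(O)=C/C(=O)[C@]1(C)C[C@@H](O[Si](CC)(CC)CC)CC1(C)C | intermediate
38 | (E)-alkenyldimethylalane from 15 (CH3 on C13, AlMe2 on C14) | CC1=C(C#C/C(C)=C/C=C/C(C)=C/[Al](C)C)C(C)(C)C[C@H](O[Si](CC)(CC)CC)[C@H]1O[Si](CC)(CC)CC | intermediate (not isolated)
39 | dimethylaluminium chelate of the enolised diketone 37 | I/C=C/C=C(C)/C=C/C=C(C)/C(O[Al](C)C)=C/C(=O)[C@]1(C)C[C@@H](O[Si](CC)(CC)CC)CC1(C)C | intermediate (not isolated)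
40 | (3S,4S,3'S,5'R)-8'-hydroxy-3,4,3'-tris[(triethylsilyl)oxy]-7,8-didehydro-β,κ-caroten-6'-one | CC1=C(C#C/C(C)=C/C=C/C(C)=C/C=C/C=C(C)/C=C/C=C(C)/C(O)=C/C(=O)[C@]2(C)C[C@@H](O[Si](CC)(CC)CC)CC2(C)C)C(C)(C)C[C@H](O[Si](CC)(CC)CC)[C@H]1O[Si](CC)(CC)CC | intermediate
41 | (3S,4S,3'S,5'R)-3,4,3',8'-tetrahydroxy-7,8-didehydro-β,κ-caroten-6'-one | CC1=C(C#C/C(C)=C/C=C/C(C)=C/C=C/C=C(C)/C=C/C=C(C)/C(O)=C/C(=O)[C@]2(C)C[C@@H](O)CC2(C)C)C(C)(C)C[C@H](O)[C@H]1O | target

**Totals and risks**

Total step count: 29.
Longest linear sequence: 13 steps (7 → 16 → 17 → 19 → 21 → 22 → 23 → 24 → 25 → 26 → 36 → 37 → 40 → 41; steps 11–19 and 26–29).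

Steps most likely to fail:

1. Step 28 (key step). What may go wrong: protonolysis of the alkenylaluminium or alkenylzinc species by acidic sites of the partner, transfer of methyl instead of alkenyl to palladium, or loss of double-bond geometry in the aluminium-to-zinc-to-palladium relay, so that little cross-coupled product forms. Fallback: the two events are separated and the union is made by a neutral tin-based coupling. Setting out from 15, the same Cp2ZrCl2/Me3Al methylalumination is quenched with I2 to give the alkenyl iodide {[(1S,2S)-4-[(3E,5E,7E)-8-iodo-3,7-dimethylocta-3,5,7-trien-1-yn-1-yl]-3,5,5-trimethylcyclohex-3-ene-1,2-diyl]bis(oxy)}bis(triethylsilane) F1. Iodine–lithium exchange (t-BuLi, Et2O, −78 °C) and trapping with Bu3SnCl gives the alkenylstannane {[(1S,2S)-3,5,5-trimethyl-4-[(3E,5E,7E)-3,7-dimethyl-8-(tributylstannyl)octa-3,5,7-trien-1-yn-1-yl]cyclohex-3-ene-1,2-diyl]bis(oxy)}bis(triethylsilane) F2. Stille coupling of F2 with the free enol 37 (Pd2(dba)3, AsPh3, NMP, 23 °C, dark) forms the same C14–C15 bond and comes back to the route at 40.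

2. Step 16 (ring contraction). What may go wrong: the free hydroxyl ties up the Lewis acid and the tertiary cation is diverted into a 1,2-methyl shift (tetramethylcyclohexanones) or proton loss (allylic alcohols) instead of migration of the ring bond. Fallback: the order of inversion and ring contraction is exchanged, so that the rearrangement runs on a silyl-protected epoxide with the arrangement of a natural 5,6-epoxy-3-hydroxy end group. Setting out from 22, Mitsunobu reaction with 4-nitrobenzoic acid gives (1R,3S,6S)-1,5,5,6-tetramethyl-7-oxabicyclo[4.1.0]heptan-3-yl 4-nitrobenzoate F3. Methanolysis (K2CO3, MeOH) gives the anti-epoxy alcohol (1R,3S,6S)-1,5,5,6-tetramethyl-7-oxabicyclo[4.1.0]heptan-3-ol F4, and Et3SiCl/imidazole gives triethyl{[(1R,3S,6S)-1,5,5,6-tetramethyl-7-oxabicyclo[4.1.0]heptan-3-yl]oxy}silane F5. Lewis-acid ring contraction of F5 (BF3·OEt2, CH2Cl2, −78 °C) comes back to the route at 26.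

3. Step 9 (directed reduction). What may go wrong: the weak triacetoxyborohydride fails to reduce the hindered, cross-conjugated carbonyl, or non-directed hydride delivery and enolisation of the α-ketol give the cis-diol or C3 epimers. Fallback: catalyst control replaces substrate direction, on the silyl ether. Setting out from 12, Corey–Bakshi–Shibata reduction ((S)-2-methyl-CBS-oxazaborolidine, catecholborane, toluene, −78 °C), in which the alkenyl side acts as the large group, gives (1S,6S)-6-[(tert-butyldimethylsilyl)oxy]-2,4,4-trimethyl-3-[(3E,5E)-3-methyl-8-(trimethylsilyl)octa-3,5-dien-1,7-diyn-1-yl]cyclohex-2-en-1-ol F6. Bu4NF in THF then removes both silyl groups and comes back to the route at 14.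

**Further compounds**

F1 | step 28 | {[(1S,2S)-4-[(3E,5E,7E)-8-iodo-3,7-dimethylocta-3,5,7-trien-1-yn-1-yl]-3,5,5-trimethylcyclohex-3-ene-1,2-diyl]bis(oxy)}bis(triethylsilane) | CC1=C(C#C/C(C)=C/C=C/C(C)=C/I)C(C)(C)C[C@H](O[Si](CC)(CC)CC)[C@H]1O[Si](CC)(CC)CC
F2 | step 28 | {[(1S,2S)-3,5,5-trimethyl-4-[(3E,5E,7E)-3,7-dimethyl-8-(tributylstannyl)octa-3,5,7-trien-1-yn-1-yl]cyclohex-3-ene-1,2-diyl]bis(oxy)}bis(triethylsilane) | CC1=C(C#C/C(C)=C/C=C/C(C)=C/[Sn](CCCC)(CCCC)CCCC)C(C)(C)C[C@H](O[Si](CC)(CC)CC)[C@H]1O[Si](CC)(CC)CC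
F3 | step 16 | (1R,3S,6S)-1,5,5,6-tetramethyl-7-oxabicyclo[4.1.0]heptan-3-yl 4-nitrobenzoate | CC1(C)C[C@H](OC(=O)c2ccc(cc2)[N+](=O)[O-])C[C@@]2(C)O[C@@]12C
F4 | step 16 | (1R,3S,6S)-1,5,5,6-tetramethyl-7-oxabicyclo[4.1.0]heptan-3-ol | CC1(C)C[C@H](O)C[C@@]2(C)O[C@@]12C
F5 | step 16 | triethyl{[(1R,3S,6S)-1,5,5,6-tetramethyl-7-oxabicyclo[4.1.0]heptan-3-yl]oxy}silane | CC1(C)C[C@H](O[Si](CC)(CC)CC)C[C@@]2(C)O[C@@]12C
F6 | step 9 | (1S,6S)-6-[(tert-butyldimethylsilyl)oxy]-2,4,4-trimethyl-3-[(3E,5E)-3-methyl-8-(trimethylsilyl)octa-3,5-dien-1,7-diyn-1-yl]cyclohex-2-en-1-ol | CC1=C(C#C/C(C)=C/C=C/C#C[Si](C)(C)C)C(C)(C)C[C@H](O[Si](C)(C)C(C)(C)C)[C@H]1O
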